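**Plan**

1. Retrosynthesis: the dihydrofuran ring is cut at C3a–C3 and at O1–C2, which divides the target into two hispidin units. Each unit is then cut at its styryl C=C into triacetic acid lactone and protocatechualdehyde.
2. Enabling feature: in pyrone ring A the C3 carbon and the C4 oxygen form the C–C–O unit of a β-keto lactone, so a carbene at C3 (flanked by two carbonyls) acts as a 1,3-dipole equivalent. The styryl C=C of the second unit is polarised by its para-oxygenated aryl ring, so the oxygen ends on the benzylic carbon.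
3. Forward: silylated aldehyde plus lactone dianion, aldol addition and dehydration give bis-silyl hispidin. This one intermediate is divided into a 3-diazo-pyran-2,4-dione (diazo transfer) and a 4-O-protected styrylpyrone (Mitsunobu).
4. The two halves are joined by an enantioselective Rh(II)-carbenoid formal [3+2] cycloaddition that closes the dihydrofuran as the last ring. One fluoride step then removes all protecting groups.
5. Stereochemistry: C3 from the chiral Rh(II) carboxylate in the C–C bond-forming event; C2 from trans-selective ring closure (substrate control); both E-alkenes from thermodynamically controlled dehydration.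

Key step: step 6

Assumption: the sense of induction of the Rh(II) catalyst cannot be predicted with confidence for this substrate pair; its hand is not assigned in advance, and the first run would point to the one needed for the (2S,3S) series. Abbreviations: TBS = tert-butyldimethylsilyl, TBSO = tert-butyldimethylsilyloxy, TMSE = 2-(trimethylsilyl)ethyl.

**Route**

Step 1
Reactants: 1 3,4-dihydroxybenzaldehyde
Product: 2 3,4-bis(tert-butyldimethylsilyloxy)benzaldehyde
Conditions: TBSCl (2.4 equiv), imidazole (5 equiv), DMF, 0 °C → rt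
Reagents that add atoms: tert-butyldimethylsilyl chloride (TBSCl), CC(C)(C)[Si](C)(C)Cl
Why: standard silyl ether formation on both phenols, which keeps the aryl ring electron-rich for step 6 and gives groups that leave with fluoride at the end.

Step 2
Reactants: 3 4-hydroxy-6-methyl-2H-pyran-2-one (triacetic acid lactone); 2 3,4-bis(tert-butyldimethylsilyloxy)benzaldehyde
Product: 5 6-{2-[3,4-bis(TBSO)phenyl]-2-hydroxyethyl}-4-hydroxy-2H-pyran-2-one (racemic carbinol), via dilithio dianion 4 (not isolated)
Conditions: LDA (2.3 equiv), THF–DMPU, −78 °C, 1 h; then 2 (0.9 equiv), −78 → −40 °C; AcOH quench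
Reagents that add atoms: none
Why: vinylogous aldol addition of the lactone dianion, which should react at its most basic site, the C6 methylene carbon, with the non-enolisable aldehyde; the carbinol centre is racemic and is removed in step 3.

Step 3
Reactants: 5 6-{2-[3,4-bis(TBSO)phenyl]-2-hydroxyethyl}-4-hydroxy-2H-pyran-2-one
Product: 6 6-{(E)-2-[3,4-bis(TBSO)phenyl]ethenyl}-4-hydroxy-2H-pyran-2-one (bis-TBS hispidin)
Conditions: CSA (10 mol%), toluene (0.02 M), 4 Å MS, 80 °C
Reagents that add atoms: none
Why: acid-catalysed E1 dehydration of the electron-rich benzylic alcohol should place the new alkene in conjugation with both rings, with the E isomer as the thermodynamic product.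

Step 4
Reactants: 6 6-{(E)-2-[3,4-bis(TBSO)phenyl]ethenyl}-4-hydroxy-2H-pyran-2-one
Product: 7 6-{(E)-2-[3,4-bis(TBSO)phenyl]ethenyl}-3-diazo-2H-pyran-2,4(3H)-dione
Conditions: p-ABSA (1.1 equiv), Et3N (1.5 equiv), MeCN, 0 °C → rt
Reagents that add atoms: 4-acetamidobenzenesulfonyl azide (p-ABSA), CC(=O)Nc1ccc(cc1)S(=O)(=O)N=[N+]=[N-]
Why: Regitz diazo transfer to C3 of the cyclic β-keto lactone, as known for 4-hydroxycoumarin and 4-hydroxy-6-methyl-2-pyrone, should give a stable 2-diazo-1,3-dicarbonyl compound.

Step 5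
Reactants: 6 6-{(E)-2-[3,4-bis(TBSO)phenyl]ethenyl}-4-hydroxy-2H-pyran-2-one
Product: 8 6-{(E)-2-[3,4-bis(TBSO)phenyl]ethenyl}-4-[2-(trimethylsilyl)ethoxy]-2H-pyran-2-one
Conditions: Me3SiCH2CH2OH (1.3 equiv), PPh3 (1.3 equiv), DIAD (1.3 equiv), THF, 0 °C → rt
Reagents that add atoms: 2-(trimethylsilyl)ethanol, C[Si](C)(C)CCO
Why: Mitsunobu O-alkylation of the acidic 4-hydroxy-2-pyrone is known to give the 4-alkoxy-2-pyrone, and the TMSE vinylogous ester should survive the carbenoid step yet fragment with fluoride.

Step 6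
Reactants: 7 6-{(E)-2-[3,4-bis(TBSO)phenyl]ethenyl}-3-diazo-2H-pyran-2,4(3H)-dione; 8 6-{(E)-2-[3,4-bis(TBSO)phenyl]ethenyl}-4-[2-(trimethylsilyl)ethoxy]-2H-pyran-2-one
Product: 11 (2S,3S)-2-[3,4-bis(TBSO)phenyl]-6-{(E)-2-[3,4-bis(TBSO)phenyl]ethenyl}-3-{2-oxo-4-[2-(trimethylsilyl)ethoxy]-2H-pyran-6-yl}-2,3-dihydro-4H-furo[3,2-c]pyran-4-one, via rhodium carbenoid 9 (not isolated), via benzylic zwitterion 10 (not isolated)
Conditions: Rh2(TCPTTL)4 (2 mol%; single enantiomer, chosen for (2S,3S)-11), 8 (3 equiv), 4 Å MS, PhCF3, 50 °C, 7 added over 8 h by syringe pump; excess 8 recovered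
Reagents that add atoms: none
Why: Proposed new method: the chiral Rh(II) carboxylate should expel N2 from 7 to give the electrophilic acceptor/acceptor carbenoid 9, which attacks the styryl C=C of 8 at the carbon next to the pyrone ring, because the positive charge then develops at the benzylic carbon para to a silyloxy group, giving zwitterion 10 (a donor–acceptor spirocyclopropane, if formed, would ionise to the same species); the closest known reaction type is the Rh2(OAc)4-catalysed formal [3+2] cycloaddition of cyclic 2-diazo-1,3-dicarbonyl compounds such as 3-diazochromane-2,4-dione with styrenes and enol ethers to give fused 2,3-dihydrofurans, together with enantioselective cyclopropanation of styrenes by acceptor/acceptor carbenoids under phthalimido-amino-acid Rh(II) catalysts. The dihydrofuran ring then closes by 5-exo-trig attack of the in-plane lone pair of the C4 enolate oxygen on the benzylic cation (O-alkylation). C3 is created in the metal-bound C–C bond-forming event, since the alkene is 1,2-disubstituted, so the chiral carboxylate pocket can choose the alkene face (catalyst control), in contrast to terminal alkenes, where the only stereocentre arises after the metal has left. C2 is set in the ring closure under substrate control, the aryl group going anti to the C3 pyronyl group, which is also the thermodynamically preferred trans arrangement. The step needs regioselectivity (secured by the para-silyloxyaryl donor on one alkene carbon and the acceptor pyrone on the other), closure through the ketone oxygen and not the lactone carbonyl oxygen (the more nucleophilic enolate terminus, which also leaves the more stable 2-pyrone), and chemoselectivity for the alkene of 8 over the styryl groups of 7 and 11 (excess 8, slow addition of 7, and deactivation of the styryl group of 7 by the cross-conjugated diazo dione).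

Step 7
Reactants: 11 (2S,3S)-2-[3,4-bis(TBSO)phenyl]-6-{(E)-2-[3,4-bis(TBSO)phenyl]ethenyl}-3-{2-oxo-4-[2-(trimethylsilyl)ethoxy]-2H-pyran-6-yl}-2,3-dihydro-4H-furo[3,2-c]pyran-4-one
Product: 12 hypholomine B, (2S,3S)-2-(3,4-dihydroxyphenyl)-6-[(E)-2-(3,4-dihydroxyphenyl)ethenyl]-3-(4-hydroxy-2-oxo-2H-pyran-6-yl)-2,3-dihydro-4H-furo[3,2-c]pyran-4-one
Conditions: TBAF (10 equiv), AcOH (12 equiv), degassed THF–DMF, Ar, 0 °C → rt; aq. citric acid work-up; Sephadex LH-20
Reagents that add atoms: none
Why: fluoride-induced cleavage of the four aryl silyl ethers and β-fragmentation of the TMSE vinylogous ester (loss of ethylene) should free all five hydroxyl groups, while the acetic acid buffer keeps the phenols protonated so that neither stereocentre is touched.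

**Compound list**

1 | 3,4-dihydroxybenzaldehyde (protocatechualdehyde) | O=Cc1ccc(O)c(O)c1 | starting material
2 | 3,4-bis(tert-butyldimethylsilyloxy)benzaldehyde | O=Cc1ccc(O[Si](C)(C)C(C)(C)C)c(O[Si](C)(C)C(C)(C)C)c1 | intermediate
3 | 4-hydroxy-6-methyl-2H-pyran-2-one (triacetic acid lactone) | Cc1cc(O)cc(=O)o1 | starting material
4 | dilithio dianion of 3, dilithium 6-methylidene-6H-pyran-2,4-bis(olate) (not isolated) | [Li+].[Li+].C=C1C=C([O-])C=C([O-])O1 | intermediate
5 | 6-{2-[3,4-bis(TBSO)phenyl]-2-hydroxyethyl}-4-hydroxy-2H-pyran-2-one (racemic carbinol) | O=c1cc(O)cc(CC(O)c2ccc(O[Si](C)(C)C(C)(C)C)c(O[Si](C)(C)C(C)(C)C)c2)o1 | intermediate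
6 | 6-{(E)-2-[3,4-bis(TBSO)phenyl]ethenyl}-4-hydroxy-2H-pyran-2-one (bis-TBS hispidin) | O=c1cc(O)cc(/C=C/c2ccc(O[Si](C)(C)C(C)(C)C)c(O[Si](C)(C)C(C)(C)C)c2)o1 | intermediate
7 | 6-{(E)-2-[3,4-bis(TBSO)phenyl]ethenyl}-3-diazo-2H-pyran-2,4(3H)-dione | [N-]=[N+]=C1C(=O)OC(/C=C/c2ccc(O[Si](C)(C)C(C)(C)C)c(O[Si](C)(C)C(C)(C)C)c2)=CC1=O | intermediate
8 | 6-{(E)-2-[3,4-bis(TBSO)phenyl]ethenyl}-4-[2-(trimethylsilyl)ethoxy]-2H-pyran-2-one | O=c1cc(OCC[Si](C)(C)C)cc(/C=C/c2ccc(O[Si](C)(C)C(C)(C)C)c(O[Si](C)(C)C(C)(C)C)c2)o1 | intermediate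
9 | rhodium carbenoid at C3 of the pyran-2,4-dione derived from 7 (carboxylate ligands and second Rh omitted in the SMILES; not isolated) | O=C1OC(/C=C/c2ccc(O[Si](C)(C)C(C)(C)C)c(O[Si](C)(C)C(C)(C)C)c2)=CC(=O)C1=[Rh] | intermediate
10 | benzylic zwitterion: pyran-2,4-dione enolate joined through its C3 to the carbon bearing the TMSE-protected pyrone, next to the bis(TBSO)benzyl cation, configured as in 11 (not isolated) | O=c1cc(OCC[Si](C)(C)C)cc([C@H]([CH+]c2ccc(O[Si](C)(C)C(C)(C)C)c(O[Si](C)(C)C(C)(C)C)c2)C2=C([O-])C=C(/C=C/c3ccc(O[Si](C)(C)C(C)(C)C)c(O[Si](C)(C)C(C)(C)C)c3)OC2=O)o1 | intermediate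
11 | (2S,3S)-2-[3,4-bis(TBSO)phenyl]-6-{(E)-2-[3,4-bis(TBSO)phenyl]ethenyl}-3-{2-oxo-4-[2-(trimethylsilyl)ethoxy]-2H-pyran-6-yl}-2,3-dihydro-4H-furo[3,2-c]pyran-4-one (trans) | O=c1cc(OCC[Si](C)(C)C)cc([C@H]2c3c(cc(/C=C/c4ccc(O[Si](C)(C)C(C)(C)C)c(O[Si](C)(C)C(C)(C)C)c4)oc3=O)O[C@@H]2c2ccc(O[Si](C)(C)C(C)(C)C)c(O[Si](C)(C)C(C)(C)C)c2)o1 | intermediate
12 | hypholomine B, (2S,3S)-2-(3,4-dihydroxyphenyl)-6-[(E)-2-(3,4-dihydroxyphenyl)ethenyl]-3-(4-hydroxy-2-oxo-2H-pyran-6-yl)-2,3-dihydro-4H-furo[3,2-c]pyran-4-one | O=c1cc(O)cc([C@H]2c3c(cc(/C=C/c4ccc(O)c(O)c4)oc3=O)O[C@@H]2c2ccc(O)c(O)c2)o1 | target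

**Summary**

Total step count: 7. Longest linear sequence: 6 steps (steps 1, 2, 3, 4, 6, 7; step 5 is the side branch from 6).

Steps most likely to fail:

1. Step 6 (proposed new method). The catalyst may exert little control over the alkene face if C–C bond formation takes place outside the chiral pocket. The carbenoid may also be consumed by the styryl groups of 7 or 11, or by the enol-ether position of the pyrone in 8, and ring closure may go partly through the lactone oxygen. The fallback sets out from 7 and 8 and uses the known achiral reaction: Rh2(OAc)4 (2 mol%) in fluorobenzene at 60 °C should give the trans-dihydrofuran as the racemate, that is 11 together with its (2R,3R) enantiomer F1. The two would be separated by preparative HPLC on a chiral stationary phase (immobilised amylose tris(3,5-dimethylphenylcarbamate)), and the route is rejoined at 11. The absolute configuration then comes from resolution and no longer from the catalyst.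

2. Step 3. The benzylic cation of the E1 pathway may be captured by the nucleophilic C3 position of a second 4-hydroxypyrone (Friedel–Crafts-type C-alkylation leading to oligomers), and the acid may remove silyl groups. The fallback sets out from 5 and comes back at 6 without a free cation. Acetylation of both hydroxyl groups (Ac2O, Et3N, DMAP, CH2Cl2) should give the diacetate 4-acetoxy-6-{2-acetoxy-2-[3,4-bis(TBSO)phenyl]ethyl}-2H-pyran-2-one F2. DBU in THF should then remove the benzylic acetate by E1cB elimination through the vinylogous pyrone enolate to give the enol acetate 4-acetoxy-6-{(E)-2-[3,4-bis(TBSO)phenyl]ethenyl}-2H-pyran-2-one F3. Its vinylogous anhydride should be cleaved by morpholine (1.1 equiv, THF, 0 °C) without loss of the aryl silyl ethers, which returns 6.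

3. Step 7. If the medium turns basic, the liberated para-phenoxide can expel the pyrone oxygen (ring opening to a quinone methide), and tautomerisation of that species to the ring-opened styrene would destroy both stereocentres. The catechols can also oxidise in air, and the TMSE group may cleave only slowly under buffered fluoride. The fallback changes the protecting-group plan; it sets out from 6 and comes back at 12. Silylation of the pyrone hydroxyl (TIPSOTf, 2,6-lutidine, CH2Cl2, −78 °C) should give the 4-(triisopropylsilyloxy) analogue of 8, F4. Cycloaddition of F4 with 7 under the conditions of step 6 should give the penta-silyl analogue of 11, F5. All five silyl groups should then be removed by KHF2 in MeOH at rt, a known mild reagent for phenolic silyl ethers that keeps the medium weakly acidic throughout, to give 12.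

Further compounds
F1 | step 6 | (2R,3R) enantiomer of 11 | O=c1cc(OCC[Si](C)(C)C)cc([C@@H]2c3c(cc(/C=C/c4ccc(O[Si](C)(C)C(C)(C)C)c(O[Si](C)(C)C(C)(C)C)c4)oc3=O)O[C@H]2c2ccc(O[Si](C)(C)C(C)(C)C)c(O[Si](C)(C)C(C)(C)C)c2)o1
F2 | step 3 | 4-acetoxy-6-{2-acetoxy-2-[3,4-bis(TBSO)phenyl]ethyl}-2H-pyran-2-one (racemic) | O=c1cc(OC(C)=O)cc(CC(OC(C)=O)c2ccc(O[Si](C)(C)C(C)(C)C)c(O[Si](C)(C)C(C)(C)C)c2)o1
F3 | step 3 | 4-acetoxy-6-{(E)-2-[3,4-bis(TBSO)phenyl]ethenyl}-2H-pyran-2-one | O=c1cc(OC(C)=O)cc(/C=C/c2ccc(O[Si](C)(C)C(C)(C)C)c(O[Si](C)(C)C(C)(C)C)c2)o1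
F4 | step 7 | 6-{(E)-2-[3,4-bis(TBSO)phenyl]ethenyl}-4-(triisopropylsilyloxy)-2H-pyran-2-one | O=c1cc(O[Si](C(C)C)(C(C)C)C(C)C)cc(/C=C/c2ccc(O[Si](C)(C)C(C)(C)C)c(O[Si](C)(C)C(C)(C)C)c2)o1
F5 | step 7 | (2S,3S)-2-[3,4-bis(TBSO)phenyl]-6-{(E)-2-[3,4-bis(TBSO)phenyl]ethenyl}-3-[2-oxo-4-(triisopropylsilyloxy)-2H-pyran-6-yl]-2,3-dihydro-4H-furo[3,2-c]pyran-4-one | O=c1cc(O[Si](C(C)C)(C(C)C)C(C)C)cc([C@H]2c3c(cc(/C=C/c4ccc(O[Si](C)(C)C(C)(C)C)c(O[Si](C)(C)C(C)(C)C)c4)oc3=O)O[C@@H]2c2ccc(O[Si](C)(C)C(C)(C)C)c(O[Si](C)(C)C(C)(C)C)c2)o1
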